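**Strategy.** Everything rests on the C5–C6 bond of ring A, the trihydroxycyclohexane: its two adjacent tertiary carbinol carbons carry cis hydroxyls, the signature of a pinacol coupling. A chiral-pool cyclohexenecarboxylate, made from the enol triflate of (4R,6R)-actinol that also supplies acetylenic ring B, is deliberately unzipped by ozonolysis to an acyclic 1,6-diketone (C5 methyl ketone, C6–C7 α-keto ester). The key step re-closes ring A by a samarium diiodide pinacol cyclisation and sets C5 and C6 in one operation, relayed from the C3 silyloxy stereocentre; the inert tetrasubstituted alkene is thereby turned into the cis-diol. C15 + C10 + C15 Wittig assembly and desilylation complete the route.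

Key step: step 5

Remark: the target is read as drawn, (3S,5R,6S,3'R) with a cis-5,6-diol; (4R,6R)-actinol is taken as a purchasable chiral-pool ketone; carotenoid numbering (C1–C7, primed for ring B) is used in the explanations.

Step 1
Reactants: 1 (4R,6R)-4-hydroxy-2,2,6-trimethylcyclohexan-1-one ((4R,6R)-actinol)
Product: 2 (4R,6R)-4-(tert-butyldimethylsilyloxy)-2,2,6-trimethylcyclohexan-1-one
Conditions: TBSCl, imidazole, DMF, rt
Reagents that add atoms: tert-butyldimethylsilyl chloride (TBSCl), CC(C)(C)[Si](C)(C)Cl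
Why: Imidazole-promoted silylation (silyl ether protection) of the unhindered secondary alcohol leaves both stereocentres untouched and blocks O-sulfonylation and alkoxide chemistry in the later steps.

Step 2
Reactants: 2 (4R,6R)-4-(tert-butyldimethylsilyloxy)-2,2,6-trimethylcyclohexan-1-one
Product: 4 (4R)-4-(tert-butyldimethylsilyloxy)-2,6,6-trimethylcyclohex-1-en-1-yl trifluoromethanesulfonate, via potassium enolate 3 (not isolated)
Conditions: KN(SiMe3)2, THF, −78 °C; then PhNTf2, −78 °C → 0 °C
Reagents that add atoms: N-phenyl-bis(trifluoromethanesulfonimide) (PhNTf2), O=S(=O)(N(c1ccccc1)S(=O)(=O)C(F)(F)F)C(F)(F)F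
Why: The ketone has a single α-hydrogen (the other α-carbon is quaternary), so only one enolate can form and its O-sulfonylation (enol triflate formation) should give the tetrasubstituted vinyl triflate, erasing the methyl-bearing stereocentre on purpose while the silyloxy centre is unaffected.

Step 3
Reactants: 4 (4R)-4-(tert-butyldimethylsilyloxy)-2,6,6-trimethylcyclohex-1-en-1-yl trifluoromethanesulfonate
Product: 5 methyl (4R)-4-(tert-butyldimethylsilyloxy)-2,6,6-trimethylcyclohex-1-ene-1-carboxylate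
Conditions: Pd(OAc)2 (5 mol %), 1,3-bis(diphenylphosphino)propane, CO (1 atm), MeOH, Et3N, DMF, 70 °C
Reagents that add atoms: carbon monoxide, [C-]#[O+]; methanol, CO
Why: Palladium-catalysed alkoxycarbonylation of a vinyl triflate (oxidative addition to zerovalent palladium, CO insertion, methanolysis of the acylpalladium) is established for hindered trimethylcyclohexenyl triflates and installs C7 at the ester oxidation level on the future C6.

Step 4
Reactants: 5 methyl (4R)-4-(tert-butyldimethylsilyloxy)-2,6,6-trimethylcyclohex-1-ene-1-carboxylate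
Product: 6 methyl (5S)-5-(tert-butyldimethylsilyloxy)-3,3-dimethyl-2,7-dioxooctanoate
Conditions: O3, CH2Cl2/MeOH, −78 °C; then Me2S, → rt
Reagents that add atoms: ozone, [O-][O+]=O
Why: Ozonolysis with reductive work-up (Criegee cleavage, the carbonyl oxide trapped by methanol and reduced by Me2S) should cut the only C=C bond and turn its two carbons into the C5 methyl ketone and the C6 α-keto ester, the silyloxy stereocentre being untouched (its descriptor changes from R to S only through the priority rules).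

Step 5
Reactants: 6 methyl (5S)-5-(tert-butyldimethylsilyloxy)-3,3-dimethyl-2,7-dioxooctanoate
Product: 8 methyl (1S,2R,4S)-4-(tert-butyldimethylsilyloxy)-1,2-dihydroxy-2,6,6-trimethylcyclohexane-1-carboxylate, via samarium ketyl 7 (not isolated)
Conditions: SmI2 (2.5 equiv), THF, −78 °C → −20 °C; then aq. NH4Cl
Reagents that add atoms: none
Why: SmI2 should first reduce the far more electron-poor C6 carbonyl of the α-keto ester to an ester-chelated ketyl of trivalent samarium, whose carbon adds to the C5 methyl ketone held on the same metal, and a second equivalent of SmI2 reduces the resulting oxygen radical, so that a samarium diolate forms and is protonated on work-up (if the ketyl is reduced first, the samarium enediolate reaches the same diolate by aldol addition). The closest known reaction type is the SmI2-mediated intramolecular pinacol coupling of 1,6-dicarbonyl compounds to cis-cyclohexane-1,2-diols. Ring A is closed by 6-exo attack of the C6 ketyl carbon on the C5 carbonyl carbon through a chair-like transition state. The cis relationship of the C5 and C6 hydroxyls is imposed by the samarium ion that bridges both oxygens during bond formation, and the facial sense is controlled by the existing C3 stereocentre: its bulky, non-chelating silyloxy group sits equatorial and the C5 methyl also takes an equatorial site to avoid a 1,3-diaxial clash with the axial C1 methyl, which places O5 axial, O6 equatorial and the ester axial, i.e. the (1S,2R,4S) isomer. The step needs ketyl formation at C6 only and cyclisation instead of plain reduction or elimination, which the large difference in reduction potential between the two carbonyls, the absence of a proton source during the reduction and the quaternary C1 next to C6 (no α-hydrogen, no α-leaving group) should secure.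

Step 6
Reactants: 8 methyl (1S,2R,4S)-4-(tert-butyldimethylsilyloxy)-1,2-dihydroxy-2,6,6-trimethylcyclohexane-1-carboxylate
Product: 9 methyl (1S,2R,4S)-4-(tert-butyldimethylsilyloxy)-2,6,6-trimethyl-1,2-bis(trimethylsilyloxy)cyclohexane-1-carboxylate
Conditions: TMSOTf, 2,6-lutidine, CH2Cl2, −78 °C → 0 °C
Reagents that add atoms: trimethylsilyl trifluoromethanesulfonate (TMSOTf), C[Si](C)(C)OS(=O)(=O)C(F)(F)F
Why: Silyl triflate silylation with a hindered pyridine base is the standard way to cap tertiary alcohols and masks both tertiary hydroxyls so that no alkoxide can trigger retro-aldol cleavage or α-ketol rearrangement once C7 becomes an aldehyde.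

Step 7
Reactants: 9 methyl (1S,2R,4S)-4-(tert-butyldimethylsilyloxy)-2,6,6-trimethyl-1,2-bis(trimethylsilyloxy)cyclohexane-1-carboxylate
Product: 11 (1S,2R,4S)-4-(tert-butyldimethylsilyloxy)-2,6,6-trimethyl-1,2-bis(trimethylsilyloxy)cyclohexane-1-carbaldehyde, via aluminium hemiacetal 10 (not isolated)
Conditions: (i-Bu)2AlH (1.3 equiv), CH2Cl2, −78 °C; then aq. potassium sodium tartrate
Reagents that add atoms: none
Why: Partial ester reduction with (i-Bu)2AlH at low temperature should stop at the tetrahedral aluminium hemiacetal, here additionally shielded by the two flanking fully substituted carbons, and hydrolysis on work-up releases the non-enolisable aldehyde.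

Step 8
Reactants: 11 (1S,2R,4S)-4-(tert-butyldimethylsilyloxy)-2,6,6-trimethyl-1,2-bis(trimethylsilyloxy)cyclohexane-1-carbaldehyde; 12 ethyl (2E)-4-(diethoxyphosphoryl)-3-methylbut-2-enoate
Product: 14 ethyl (2E,4E)-5-[(1S,2R,4S)-4-(tert-butyldimethylsilyloxy)-2,6,6-trimethyl-1,2-bis(trimethylsilyloxy)cyclohexyl]-3-methylpenta-2,4-dienoate, via lithium phosphonate anion 13 (not isolated)
Conditions: 12, LiN(SiMe3)2, THF/DMPU, −78 °C → 0 °C; then 11, 0 °C → rt
Reagents that add atoms: none
Why: Horner–Wadsworth–Emmons olefination with the vinylogous C5 phosphonate is the classical C10 + C5 chain extension of carotenoid chemistry and should give the (E)-C7=C8 bond from the bulky non-enolisable aldehyde while the reagent carries its (E)-trisubstituted C9=C10 bond into the product.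

Step 9
Reactants: 14 ethyl (2E,4E)-5-[(1S,2R,4S)-4-(tert-butyldimethylsilyloxy)-2,6,6-trimethyl-1,2-bis(trimethylsilyloxy)cyclohexyl]-3-methylpenta-2,4-dienoate
Product: 15 (2E,4E)-5-[(1S,2R,4S)-4-(tert-butyldimethylsilyloxy)-2,6,6-trimethyl-1,2-bis(trimethylsilyloxy)cyclohexyl]-3-methylpenta-2,4-dien-1-ol
Conditions: (i-Bu)2AlH (2.5 equiv), CH2Cl2, −78 °C; then aq. potassium sodium tartrate
Reagents that add atoms: none
Why: (i-Bu)2AlH reduces conjugated esters by 1,2-hydride delivery to the allylic alcohol (ester reduction) without touching the diene or the silyl ethers.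

Step 10
Reactants: 15 (2E,4E)-5-[(1S,2R,4S)-4-(tert-butyldimethylsilyloxy)-2,6,6-trimethyl-1,2-bis(trimethylsilyloxy)cyclohexyl]-3-methylpenta-2,4-dien-1-ol
Product: 17 [(2E,4E)-5-[(1S,2R,4S)-4-(tert-butyldimethylsilyloxy)-2,6,6-trimethyl-1,2-bis(trimethylsilyloxy)cyclohexyl]-3-methylpenta-2,4-dien-1-yl]triphenylphosphonium bromide, via allylic bromide 16 (not isolated)
Conditions: CBr4, PPh3, 2,6-lutidine, CH2Cl2, 0 °C; then PPh3, rt
Reagents that add atoms: carbon tetrabromide, BrC(Br)(Br)Br; triphenylphosphine, c1ccc(cc1)P(c1ccccc1)c1ccccc1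
Why: Appel bromination converts the primary allylic alcohol into the bromide under neutral conditions that spare the silyl ethers and the acid-labile tertiary allylic C6 oxygen, and the bromide is quaternised in the same flask by SN2 attack of PPh3 at the unhindered terminus.

Step 11
Reactants: 4 (4R)-4-(tert-butyldimethylsilyloxy)-2,6,6-trimethylcyclohex-1-en-1-yl trifluoromethanesulfonate; 18 (2E)-3-methylpent-2-en-4-yn-1-ol
Product: 19 (2E)-5-[(4R)-4-(tert-butyldimethylsilyloxy)-2,6,6-trimethylcyclohex-1-en-1-yl]-3-methylpent-2-en-4-yn-1-ol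
Conditions: Pd(PPh3)4 (5 mol %), CuI (10 mol %), i-Pr2NH, DMF, 50 °C
Reagents that add atoms: none
Why: Sonogashira coupling of the vinyl triflate with the terminal enyne forms the C6'–C7' bond and should deliver the 7',8'-didehydro C15 unit with the (E)-geometry of the purchased enynol retained, since the coupling does not touch the C9'=C10' bond.

Step 12
Reactants: 19 (2E)-5-[(4R)-4-(tert-butyldimethylsilyloxy)-2,6,6-trimethylcyclohex-1-en-1-yl]-3-methylpent-2-en-4-yn-1-ol
Product: 21 [(2E)-5-[(4R)-4-(tert-butyldimethylsilyloxy)-2,6,6-trimethylcyclohex-1-en-1-yl]-3-methylpent-2-en-4-yn-1-yl]triphenylphosphonium bromide, via allylic bromide 20 (not isolated)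
Conditions: CBr4, PPh3, CH2Cl2, 0 °C; then PPh3, rt
Reagents that add atoms: carbon tetrabromide, BrC(Br)(Br)Br; triphenylphosphine, c1ccc(cc1)P(c1ccccc1)c1ccccc1
Why: Appel bromination of the primary allylic alcohol followed by in-flask SN2 quaternisation with PPh3 gives the C15 Wittig salt under neutral conditions that keep the silyl ether.

Step 13
Reactants: 21 [(2E)-5-[(4R)-4-(tert-butyldimethylsilyloxy)-2,6,6-trimethylcyclohex-1-en-1-yl]-3-methylpent-2-en-4-yn-1-yl]triphenylphosphonium bromide; 22 (2E,4E,6E)-2,7-dimethylocta-2,4,6-trienedial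
Product: 24 (2E,4E,6E,8E,10E)-13-[(4R)-4-(tert-butyldimethylsilyloxy)-2,6,6-trimethylcyclohex-1-en-1-yl]-2,7,11-trimethyltrideca-2,4,6,8,10-pentaen-12-ynal, via ylide 23 (not isolated)
Conditions: NaN(SiMe3)2, THF, −78 °C; then addition to 22 (3 equiv), THF, −78 °C → rt
Reagents that add atoms: none
Why: Wittig olefination of the semi-stabilised ylide with the symmetrical C10 dialdehyde used in excess (inverse addition) should give the mono-condensation product, the conjugated C25 aldehyde, with the new C11'=C12' bond mainly (E) and any (Z) isomer removable by crystallisation or mild thermal equilibration.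

Step 14
Reactants: 17 [(2E,4E)-5-[(1S,2R,4S)-4-(tert-butyldimethylsilyloxy)-2,6,6-trimethyl-1,2-bis(trimethylsilyloxy)cyclohexyl]-3-methylpenta-2,4-dien-1-yl]triphenylphosphonium bromide; 24 (2E,4E,6E,8E,10E)-13-[(4R)-4-(tert-butyldimethylsilyloxy)-2,6,6-trimethylcyclohex-1-en-1-yl]-2,7,11-trimethyltrideca-2,4,6,8,10-pentaen-12-ynal
Product: 26 (3S,5R,6S,3'R)-3,3'-bis-O-(tert-butyldimethylsilyl)-5,6-bis-O-(trimethylsilyl)-7',8'-didehydro-5,6-dihydro-β,β-carotene-3,5,6,3'-tetrol, via ylide 25 (not isolated)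
Conditions: NaN(SiMe3)2, THF, −78 °C; then 24, −78 °C → rt, dark, argon
Reagents that add atoms: none
Why: The final C15 + C25 Wittig olefination joins the two halves at C11=C12 under aprotic conditions that keep all silyl ethers, the accompanying (11Z) isomer being a sterically hindered cis-alkene that should equilibrate to all-(E) on gentle warming.

Step 15
Reactants: 26 (3S,5R,6S,3'R)-3,3'-bis-O-(tert-butyldimethylsilyl)-5,6-bis-O-(trimethylsilyl)-7',8'-didehydro-5,6-dihydro-β,β-carotene-3,5,6,3'-tetrol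
Product: 27 (3S,5R,6S,3'R)-7',8'-didehydro-5,6-dihydro-β,β-carotene-3,5,6,3'-tetrol (the target)
Conditions: TBAF, THF, 0 °C → rt, dark, argon
Reagents that add atoms: none
Why: Fluoride-mediated desilylation removes the two tert-butyldimethylsilyl and two trimethylsilyl ethers under non-acidic conditions that the polyene, the enyne and the acid-sensitive tertiary allylic 6-hydroxyl should tolerate, and no stereocentre is affected.

**Compound list**

1 | (4R,6R)-4-hydroxy-2,2,6-trimethylcyclohexan-1-one ((4R,6R)-actinol) | C[C@H]1C(=O)C(C)(C)C[C@H](O)C1 | starting material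
2 | (4R,6R)-4-(tert-butyldimethylsilyloxy)-2,2,6-trimethylcyclohexan-1-one | C[C@H]1C(=O)C(C)(C)C[C@H](O[Si](C)(C)C(C)(C)C)C1 | intermediate
3 | potassium (4R)-4-(tert-butyldimethylsilyloxy)-2,6,6-trimethylcyclohex-1-en-1-olate | CC1=C([O-])C(C)(C)C[C@H](O[Si](C)(C)C(C)(C)C)C1.[K+] | intermediate (not isolated)
4 | (4R)-4-(tert-butyldimethylsilyloxy)-2,6,6-trimethylcyclohex-1-en-1-yl trifluoromethanesulfonate | CC1=C(OS(=O)(=O)C(F)(F)F)C(C)(C)C[C@H](O[Si](C)(C)C(C)(C)C)C1 | intermediate
5 | methyl (4R)-4-(tert-butyldimethylsilyloxy)-2,6,6-trimethylcyclohex-1-ene-1-carboxylate | CC1=C(C(=O)OC)C(C)(C)C[C@H](O[Si](C)(C)C(C)(C)C)C1 | intermediate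
6 | methyl (5S)-5-(tert-butyldimethylsilyloxy)-3,3-dimethyl-2,7-dioxooctanoate | COC(=O)C(=O)C(C)(C)C[C@H](O[Si](C)(C)C(C)(C)C)CC(C)=O | intermediate
7 | ketyl of trivalent samarium from 6 (carbon radical at C2 bearing an O–SmI2 group, (5S)) | COC(=O)[C](O[Sm](I)I)C(C)(C)C[C@H](O[Si](C)(C)C(C)(C)C)CC(C)=O | intermediate (not isolated)
8 | methyl (1S,2R,4S)-4-(tert-butyldimethylsilyloxy)-1,2-dihydroxy-2,6,6-trimethylcyclohexane-1-carboxylate | COC(=O)[C@]1(O)C(C)(C)C[C@H](O[Si](C)(C)C(C)(C)C)C[C@@]1(C)O | intermediate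
9 | methyl (1S,2R,4S)-4-(tert-butyldimethylsilyloxy)-2,6,6-trimethyl-1,2-bis(trimethylsilyloxy)cyclohexane-1-carboxylate | COC(=O)[C@]1(O[Si](C)(C)C)C(C)(C)C[C@H](O[Si](C)(C)C(C)(C)C)C[C@@]1(C)O[Si](C)(C)C | intermediate
10 | diisobutylaluminium methyl hemiacetal of 9 (ring configuration as in 9) | COC(O[Al](CC(C)C)CC(C)C)[C@]1(O[Si](C)(C)C)C(C)(C)C[C@H](O[Si](C)(C)C(C)(C)C)C[C@@]1(C)O[Si](C)(C)C | intermediate (not isolated)
11 | (1S,2R,4S)-4-(tert-butyldimethylsilyloxy)-2,6,6-trimethyl-1,2-bis(trimethylsilyloxy)cyclohexane-1-carbaldehyde | O=C[C@]1(O[Si](C)(C)C)C(C)(C)C[C@H](O[Si](C)(C)C(C)(C)C)C[C@@]1(C)O[Si](C)(C)C | intermediate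
12 | ethyl (2E)-4-(diethoxyphosphoryl)-3-methylbut-2-enoate | CCOC(=O)/C=C(\C)CP(=O)(OCC)OCC | starting material
13 | lithium salt of the C4 carbanion of 12 | [Li+].CCOC(=O)/C=C(\C)[CH-]P(=O)(OCC)OCC | intermediate (not isolated)
14 | ethyl (2E,4E)-5-[(1S,2R,4S)-4-(tert-butyldimethylsilyloxy)-2,6,6-trimethyl-1,2-bis(trimethylsilyloxy)cyclohexyl]-3-methylpenta-2,4-dienoate | CCOC(=O)/C=C(C)/C=C/[C@]1(O[Si](C)(C)C)C(C)(C)C[C@H](O[Si](C)(C)C(C)(C)C)C[C@@]1(C)O[Si](C)(C)C | intermediate
15 | (2E,4E)-5-[(1S,2R,4S)-4-(tert-butyldimethylsilyloxy)-2,6,6-trimethyl-1,2-bis(trimethylsilyloxy)cyclohexyl]-3-methylpenta-2,4-dien-1-ol | OC/C=C(C)/C=C/[C@]1(O[Si](C)(C)C)C(C)(C)C[C@H](O[Si](C)(C)C(C)(C)C)C[C@@]1(C)O[Si](C)(C)C | intermediate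
16 | (2E,4E)-1-bromo analogue of 15 (allylic bromide) | BrC/C=C(C)/C=C/[C@]1(O[Si](C)(C)C)C(C)(C)C[C@H](O[Si](C)(C)C(C)(C)C)C[C@@]1(C)O[Si](C)(C)C | intermediate (not isolated)
17 | [(2E,4E)-5-[(1S,2R,4S)-4-(tert-butyldimethylsilyloxy)-2,6,6-trimethyl-1,2-bis(trimethylsilyloxy)cyclohexyl]-3-methylpenta-2,4-dien-1-yl]triphenylphosphonium bromide | [Br-].c2ccccc2[P+](c3ccccc3)(c4ccccc4)C/C=C(C)/C=C/[C@]1(O[Si](C)(C)C)C(C)(C)C[C@H](O[Si](C)(C)C(C)(C)C)C[C@@]1(C)O[Si](C)(C)C | intermediate
18 | (2E)-3-methylpent-2-en-4-yn-1-ol | C#C/C(C)=C/CO | starting material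
19 | (2E)-5-[(4R)-4-(tert-butyldimethylsilyloxy)-2,6,6-trimethylcyclohex-1-en-1-yl]-3-methylpent-2-en-4-yn-1-ol | CC1=C(C#C/C(C)=C/CO)C(C)(C)C[C@H](O[Si](C)(C)C(C)(C)C)C1 | intermediate
20 | (2E)-1-bromo analogue of 19 (allylic bromide) | CC1=C(C#C/C(C)=C/CBr)C(C)(C)C[C@H](O[Si](C)(C)C(C)(C)C)C1 | intermediate (not isolated)
21 | [(2E)-5-[(4R)-4-(tert-butyldimethylsilyloxy)-2,6,6-trimethylcyclohex-1-en-1-yl]-3-methylpent-2-en-4-yn-1-yl]triphenylphosphonium bromide | [Br-].CC1=C(C#C/C(C)=C/C[P+](c2ccccc2)(c3ccccc3)c4ccccc4)C(C)(C)C[C@H](O[Si](C)(C)C(C)(C)C)C1 | intermediate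
22 | (2E,4E,6E)-2,7-dimethylocta-2,4,6-trienedial | O=C/C(C)=C/C=C/C=C(C)/C=O | starting material
23 | phosphonium ylide from 21 | CC1=C(C#C/C(C)=C/[CH-][P+](c2ccccc2)(c3ccccc3)c4ccccc4)C(C)(C)C[C@H](O[Si](C)(C)C(C)(C)C)C1 | intermediate (not isolated)
24 | (2E,4E,6E,8E,10E)-13-[(4R)-4-(tert-butyldimethylsilyloxy)-2,6,6-trimethylcyclohex-1-en-1-yl]-2,7,11-trimethyltrideca-2,4,6,8,10-pentaen-12-ynal | CC1=C(C#C/C(C)=C/C=C/C(C)=C/C=C/C=C(C)/C=O)C(C)(C)C[C@H](O[Si](C)(C)C(C)(C)C)C1 | intermediate
25 | phosphonium ylide from 17 | c2ccccc2[P+](c3ccccc3)(c4ccccc4)[CH-]/C=C(C)/C=C/[C@]1(O[Si](C)(C)C)C(C)(C)C[C@H](O[Si](C)(C)C(C)(C)C)C[C@@]1(C)O[Si](C)(C)C | intermediate (not isolated)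
26 | (3S,5R,6S,3'R)-3,3'-bis-O-(tert-butyldimethylsilyl)-5,6-bis-O-(trimethylsilyl)-7',8'-didehydro-5,6-dihydro-β,β-carotene-3,5,6,3'-tetrol | CC1=C(C#C/C(C)=C/C=C/C(C)=C/C=C/C=C(C)/C=C/C=C(C)/C=C/[C@]2(O[Si](C)(C)C)C(C)(C)C[C@H](O[Si](C)(C)C(C)(C)C)C[C@@]2(C)O[Si](C)(C)C)C(C)(C)C[C@H](O[Si](C)(C)C(C)(C)C)C1 | intermediate
27 | (3S,5R,6S,3'R)-7',8'-didehydro-5,6-dihydro-β,β-carotene-3,5,6,3'-tetrol | CC1=C(C#C/C(C)=C/C=C/C(C)=C/C=C/C=C(C)/C=C/C=C(C)/C=C/[C@]2(O)C(C)(C)C[C@H](O)C[C@@]2(C)O)C(C)(C)C[C@H](O)C1 | target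

**Step count and risks**

Total: 15 steps. Longest linear sequence: 12 steps (steps 1–10, 14, 15).

Step 5 (most at risk). The ketyl may be reduced further and protonated without closing the ring, or the ring may close through a transition state in which samarium ties O5 to the ester oxygen instead of O6, which would give the 6-epimeric trans-diol. The fallback adds a temporary tether and sets out from 6. HF·pyridine in MeCN removes the silyl group to give methyl (5S)-5-hydroxy-3,3-dimethyl-2,7-dioxooctanoate F1, which should rest as its five-membered hemiketal. Acid-catalysed lactonisation (camphorsulfonic acid, toluene, 4 Å sieves, 50 °C) then gives the α-keto-δ-lactone (6S)-4,4-dimethyl-6-(2-oxopropyl)oxane-2,3-dione F2. SmI2 in THF at −78 °C closes ring A across the lactone to the bridged lactone 4,5-dihydroxy-5,8,8-trimethyl-2-oxabicyclo[2.2.2]octan-3-one F3. Because O3 and C7 are tied together, C7 can only end cis to O3 on the new ring, which is the C6 configuration of the target, and the C5 methyl turns away from the gem-dimethyl bridge. Acidic methanolysis (HCl, MeOH) opens the strained lactone to methyl (1S,2R,4S)-1,2,4-trihydroxy-2,6,6-trimethylcyclohexane-1-carboxylate F4, and selective silylation of the secondary hydroxyl (TBSCl, imidazole, DMF) comes back to the route at 8.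

Step 8. The phosphonate anion may fail to reach the aldehyde carbon, which is buried between two fully substituted carbons, or add so slowly that the aldehyde is consumed by side reactions. The fallback sets out from 11. Takai iodo-olefination (CrCl2, CHI3, THF), which uses a small chromium carbenoid, gives the (E)-vinyl iodide tert-butyl-[(1S,3R,4S)-4-[(E)-2-iodoethenyl]-3,5,5-trimethyl-3,4-bis(trimethylsilyloxy)cyclohexyl]oxy-dimethylsilane F5. Stille coupling of F5 with (2E)-3-(tributylstannyl)but-2-en-1-ol (Pd2(dba)3, AsPh3, NMP, rt) forms the C8–C9 bond and comes back to the route at 15, bypassing 14.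

Step 7. Reduction of the hindered ester may stall at −78 °C, or the hemiacetal may collapse on warming and be over-reduced to the primary alcohol. The fallback sets out from 9. Full reduction with excess (i-Bu)2AlH at 0 °C gives [(1R,2R,4S)-4-(tert-butyldimethylsilyloxy)-2,6,6-trimethyl-1,2-bis(trimethylsilyloxy)cyclohexyl]methanol F6, and oxidation with Dess–Martin periodinane (NaHCO3, CH2Cl2) comes back to the route at 11.

Further compounds
F1 | step 5 | methyl (5S)-5-hydroxy-3,3-dimethyl-2,7-dioxooctanoate | COC(=O)C(=O)C(C)(C)C[C@H](O)CC(C)=O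
F2 | step 5 | (6S)-4,4-dimethyl-6-(2-oxopropyl)oxane-2,3-dione | O=C1C(=O)C(C)(C)C[C@H](O1)CC(C)=O
F3 | step 5 | 4,5-dihydroxy-5,8,8-trimethyl-2-oxabicyclo[2.2.2]octan-3-one (O3–C7 lactone of the acid of F4, ring A configuration as in F4) | O=C3[C@]1(O)C(C)(C)C[C@H](O3)C[C@@]1(C)O
F4 | step 5 | methyl (1S,2R,4S)-1,2,4-trihydroxy-2,6,6-trimethylcyclohexane-1-carboxylate | COC(=O)[C@]1(O)C(C)(C)C[C@H](O)C[C@@]1(C)O
F5 | step 8 | tert-butyl-[(1S,3R,4S)-4-[(E)-2-iodoethenyl]-3,5,5-trimethyl-3,4-bis(trimethylsilyloxy)cyclohexyl]oxy-dimethylsilane | I/C=C/[C@]1(O[Si](C)(C)C)C(C)(C)C[C@H](O[Si](C)(C)C(C)(C)C)C[C@@]1(C)O[Si](C)(C)C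
F6 | step 7 | [(1R,2R,4S)-4-(tert-butyldimethylsilyloxy)-2,6,6-trimethyl-1,2-bis(trimethylsilyloxy)cyclohexyl]methanol | OC[C@]1(O[Si](C)(C)C)C(C)(C)C[C@H](O[Si](C)(C)C(C)(C)C)C[C@@]1(C)O[Si](C)(C)C
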